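**Retrosynthetic overview**
1. Feature: ring B carries oxygen on four adjacent carbons, C2' (OMe), C3' (OH), C4' (OMe) and C5' (OMe), and only C1' (bonded to C3 of ring C) and C6'–H do not. C2'–C5' are read as the four ring carbons of dimethyl squarate, and C1'–C6' as a 1,1-disubstituted vinyl group on C3.
2. Ring B is cut at C5'–C6' (six-electron closure of a dienylketene) back to the 4-alkenylcyclobutenone 17. The C1'–C2' bond comes from adding alkenyllithium 14 to squarate 13.
3. O–C3' is distinguished from O–C4' on the four-membered ring: future C3' is the enone β carbon, the only site where methoxy can be swapped for benzyloxy. The base-labile carbinol oxygen (O–C2', a methyl ether in the target) is capped as OMe before the swap.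
4. 14 comes by Shapiro reaction from methyl ketone 11, which is made from (R)-chroman-3-carboxylic acid 8. C3 is set by asymmetric hydrogenation of 2H-chromene-3-carboxylic acid 7.
5. Ring order: ring A is bought (2-methoxyresorcinol), ring C is closed by salicylaldehyde/acrylonitrile annulation, and ring B is built last. O-methylation at C5' and double debenzylation finish the synthesis.

Key step: step 12

Numbering: isoflavan numbering (O1, C2–C8a, C1'–C6') is used for chroman compounds. In the cyclobutenones, C1 is the carbonyl carbon, C2 the α carbon, C3 the β carbon and C4 the sp3 carbon.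
Assumption: the ligand antipode named in step 5 is assigned by analogy with (E)-2-alkylcinnamic acids. A test run decides, and the mirror-image ligand is used if it delivers the (S)-acid.
Remark: the descriptor at C3 reads R in 8–11 and S from 12 onward only because the CIP rank of the side chain against C2 changes. The spatial arrangement never changes.

Step 1
Reactants: 1 2-methoxyresorcinol
Product: 3 2,4-dihydroxy-3-methoxybenzaldehyde, via aryl iminium chloride 2 (not isolated)
Conditions: POCl3 (1.2 equiv), DMF (1.5 equiv), MeCN, 0 °C to rt; then H2O, 50 °C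
Reagents that add atoms: N,N-dimethylformamide CN(C)C=O; water O; phosphoryl chloride O=P(Cl)(Cl)Cl (chloride only in 2)
Why: Vilsmeier–Haack formylation, in which the two equivalent positions ortho to one hydroxyl and para to the other are by far the most activated, so a single aldehyde should result after hydrolysis of 2.

Step 2
Reactants: 3 2,4-dihydroxy-3-methoxybenzaldehyde
Product: 4 4-(benzyloxy)-2-hydroxy-3-methoxybenzaldehyde
Conditions: BnBr (1.05 equiv), NaHCO3 (1.5 equiv), MeCN, 80 °C
Reagents that add atoms: benzyl bromide BrCc1ccccc1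
Why: Regioselective Williamson etherification, since the weak base ionises the 4-OH para to the formyl group while the 2-OH is held in a hydrogen bond to the aldehyde oxygen and stays free for ring C.

Step 3
Reactants: 4 4-(benzyloxy)-2-hydroxy-3-methoxybenzaldehyde; 5 acrylonitrile
Product: 6 7-(benzyloxy)-8-methoxy-2H-chromene-3-carbonitrile
Conditions: 5 (5 equiv, neat), DABCO (0.5 equiv), 80 °C
Reagents that add atoms: none
Why: DABCO-mediated Baylis–Hillman/oxa-Michael annulation of a salicylaldehyde with acrylonitrile and loss of water, a standard entry to 2H-chromene-3-carbonitriles, closes ring C through the O1–C2 and C3–C4 bonds.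

Step 4
Reactants: 6 7-(benzyloxy)-8-methoxy-2H-chromene-3-carbonitrile
Product: 7 7-(benzyloxy)-8-methoxy-2H-chromene-3-carboxylic acid
Conditions: 10% aq NaOH, EtOH, reflux; then 2 M HCl to pH 2
Reagents that add atoms: sodium hydroxide [Na+].[OH-]; water O
Why: Alkaline nitrile hydrolysis through the amide, which aryl benzyl and methyl ethers and the conjugated C3=C4 bond tolerate.

Step 5
Reactants: 7 7-(benzyloxy)-8-methoxy-2H-chromene-3-carboxylic acid
Product: 8 (3R)-7-(benzyloxy)-8-methoxychroman-3-carboxylic acid
Conditions: H2 (6 atm), [Ir(cod)((Sa,S)-DTB-Bn-SIPHOX)]BArF (1 mol %), Et3N (0.5 equiv), MeOH, rt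
Reagents that add atoms: none
Why: Carboxylate-directed asymmetric hydrogenation of an (E)-2-alkylcinnamic-acid-type olefin, in which the bound carboxylate holds C3=C4 in the chiral pocket of the spiro phosphine–oxazoline iridium catalyst so that hydrogen reaches one face only and sets C3 as R, while the homogeneous catalyst leaves the benzyl ether alone.

Step 6
Reactants: 8 (3R)-7-(benzyloxy)-8-methoxychroman-3-carboxylic acid
Product: 10 (3R)-7-(benzyloxy)-N,8-dimethoxy-N-methylchroman-3-carboxamide, via acyl imidazolide 9 (not isolated)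
Conditions: CDI (1.1 equiv), CH2Cl2, 0 °C to rt; then MeNH(OMe)·HCl (1.3 equiv), rt
Reagents that add atoms: N,O-dimethylhydroxylamine hydrochloride CNOC.Cl; 1,1'-carbonyldiimidazole O=C(n1ccnc1)n1ccnc1 (atoms only in 9)
Why: Weinreb amide formation through the acyl imidazolide needs no added base, so the C3–H next to the activated carbonyl and the ring C aryloxide in the β position are not put at risk.

Step 7
Reactants: 10 (3R)-7-(benzyloxy)-N,8-dimethoxy-N-methylchroman-3-carboxamide
Product: 11 1-[(3R)-7-(benzyloxy)-8-methoxychroman-3-yl]ethan-1-one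
Conditions: MeMgBr (1.5 equiv), THF, −20 to 0 °C; cold 0.5 M HCl
Reagents that add atoms: methylmagnesium bromide C[Mg]Br
Why: Weinreb ketone synthesis, in which N-methoxy chelation stops the Grignard addition after one methyl transfer and the ketone is released only in the cold acidic quench, so neither enolisation at C3 nor β-elimination of the aryloxide should erode the stereocentre.

Step 8
Reactants: 11 1-[(3R)-7-(benzyloxy)-8-methoxychroman-3-yl]ethan-1-one
Product: 12 N'-{(1E)-1-[(3S)-7-(benzyloxy)-8-methoxychroman-3-yl]ethylidene}-2,4,6-triisopropylbenzenesulfonohydrazide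
Conditions: 2,4,6-triisopropylbenzenesulfonohydrazide (1.05 equiv), THF, rt, no acid
Reagents that add atoms: 2,4,6-triisopropylbenzenesulfonohydrazide CC(C)c1cc(C(C)C)c(S(=O)(=O)NN)c(C(C)C)c1
Why: Arenesulfonylhydrazone condensation proceeds at room temperature without acid for a methyl ketone and should give the E isomer with the sulfonamide nitrogen syn to CH3, no bond at C3 being touched.

Step 9
Reactants: 12 trisylhydrazone of ketone 11; 13 dimethyl squarate
Product: 15 4-{1-[(3S)-7-(benzyloxy)-8-methoxychroman-3-yl]ethenyl}-4-hydroxy-2,3-dimethoxycyclobut-2-en-1-one (both C4 epimers), via alkenyllithium 14 (not isolated)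
Conditions: n-BuLi (2.05 equiv), THF, −78 °C, then 0 °C until N2 evolution ends, back to −78 °C; cannula into 13 (1.3 equiv), THF, −78 °C; sat aq NH4Cl, −78 °C
Reagents that add atoms: n-butyllithium [Li]CCCC (lithium only in 14)
Why: Shapiro reaction followed by 1,2-addition of an alkenyllithium to a squarate ester, in which the syn-directed second deprotonation takes a CH3 proton rather than C3–H, loss of sulfinate and N2 gives 14 with C3 intact, inverse addition to excess 13 stops at mono-addition to one of two equivalent carbonyl groups, and the new carbinol centre forms without control because it becomes planar in step 12.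

Step 10
Reactants: 15 4-alkenyl-4-hydroxy-2,3-dimethoxycyclobutenone
Product: 16 4-{1-[(3S)-7-(benzyloxy)-8-methoxychroman-3-yl]ethenyl}-2,3,4-trimethoxycyclobut-2-en-1-one (both C4 epimers)
Conditions: MeI (10 equiv), Ag2O (2 equiv), MeCN, rt, dark
Reagents that add atoms: iodomethane CI
Why: Purdie O-methylation runs close to neutrality, which is needed because the alkoxide of a 4-hydroxycyclobutenone is prone to ring opening and acid ionises the carbinol, and the oxygen capped here is O–C2', which the target carries as a methyl ether anyway.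

Step 11
Reactants: 16 4-alkenyl-2,3,4-trimethoxycyclobutenone
Product: 17 3-(benzyloxy)-4-{1-[(3S)-7-(benzyloxy)-8-methoxychroman-3-yl]ethenyl}-2,4-dimethoxycyclobut-2-en-1-one (both C4 epimers)
Conditions: BnOH (10 equiv), KOt-Bu (0.1 equiv), 4 Å molecular sieves, THF, 0 °C to rt
Reagents that add atoms: benzyl alcohol OCc1ccccc1
Why: Vinylogous transesterification by conjugate addition–elimination, as known for squarate esters, in which only C3 as the enone β carbon can accept benzyl oxide and expel methoxide (the C2 methoxy sits on the α carbon, the C4 methoxy on an sp3 carbon), 16 has no acidic hydrogen, and excess benzyl alcohol plus uptake of methanol by the sieves shift the equilibrium.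

Step 12
Reactants: 17 3-(benzyloxy)-4-alkenyl-2,4-dimethoxycyclobutenone
Product: 20 (3S)-7,3'-bis(benzyloxy)-5'-hydroxy-8,2',4'-trimethoxyisoflavan, via (Z)-dienylketene 18 (not isolated), via cyclohexa-2,4-dienone 19 (not isolated)
Conditions: degassed p-xylene (0.02 M), 135 °C, Ar
Reagents that add atoms: none
Why: Heat breaks the C1–C4 bond of the cyclobutenone (carbonyl carbon = future C5', methoxy-bearing sp3 carbon = future C2') in a strain-releasing conrotatory four-electron opening; the donor OMe on C4 turns outward, so the alkenyl group turns inward to give (Z)-dienylketene 18, and a ketene from the opposite rotation can only reclose to 17 and try again. Ring B then closes by a thermal six-electron disrotatory electrocyclisation that joins the ketene carbon C5' to the vinyl CH2 (C6'), and dienone 19 enolises at once to phenol 20, which makes the sequence irreversible. The closest known reaction type is the Moore rearrangement of 4-alkenyl-4-hydroxy- or 4-alkoxy-2,3-dialkoxycyclobutenones, for instance of the isopropenyllithium adduct of dimethyl squarate, which has the same 1,1-disubstituted vinyl group. No stereocentre is made: C4 becomes planar, so both epimers of 17 converge, and C3 of ring C lies outside the reacting π system and meets neither acid nor base. The selectivity needed is positional, benzyloxy at C3' and not C4', and the constitution of 17 secures it, because no C–O bond is broken and ring carbon C3 (next to C4) must become C3' while C2 (next to the carbonyl) becomes C4'. High dilution and exclusion of air keep the ketene from intermolecular capture and the electron-rich phenol from oxidation.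

Step 13
Reactants: 20 (3S)-7,3'-bis(benzyloxy)-5'-hydroxy-8,2',4'-trimethoxyisoflavan
Product: 21 (3S)-7,3'-bis(benzyloxy)-8,2',4',5'-tetramethoxyisoflavan
Conditions: MeI (2 equiv), K2CO3 (2 equiv), acetone, 50 °C
Reagents that add atoms: iodomethane CI
Why: Williamson O-methylation of the single free phenol at C5', under a carbonate base that cannot touch the benzylic C3–H.

Step 14
Reactants: 21 (3S)-7,3'-bis(benzyloxy)-8,2',4',5'-tetramethoxyisoflavan
Product: 22 (3S)-7,3'-dihydroxy-8,2',4',5'-tetramethoxyisoflavan (target)
Conditions: H2 (1 atm), 10% Pd/C, EtOAc/MeOH, rt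
Reagents that add atoms: none
Why: Catalytic hydrogenolysis removes both O-benzyl groups, while the O1–C2 bond is not benzylic and C3 carries only C–C and C–H bonds, so the isoflavan core and its configuration should stay.

**Compound list**
1 | 2-methoxyresorcinol (2-methoxybenzene-1,3-diol) | COc1c(O)cccc1O | starting material
2 | (2,4-dihydroxy-3-methoxybenzylidene)dimethyliminium chloride | C[N+](C)=Cc1ccc(O)c(OC)c1O.[Cl-] | intermediate
3 | 2,4-dihydroxy-3-methoxybenzaldehyde | O=Cc1ccc(O)c(OC)c1O | intermediate
4 | 4-(benzyloxy)-2-hydroxy-3-methoxybenzaldehyde | O=Cc1ccc(OCc2ccccc2)c(OC)c1O | intermediate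
5 | acrylonitrile | C=CC#N | starting material
6 | 7-(benzyloxy)-8-methoxy-2H-chromene-3-carbonitrile | N#CC1=Cc2ccc(OCc3ccccc3)c(OC)c2OC1 | intermediate
7 | 7-(benzyloxy)-8-methoxy-2H-chromene-3-carboxylic acid | OC(=O)C1=Cc2ccc(OCc3ccccc3)c(OC)c2OC1 | intermediate
8 | (3R)-7-(benzyloxy)-8-methoxychroman-3-carboxylic acid | OC(=O)[C@H]1COc2c(ccc(OCc3ccccc3)c2OC)C1 | intermediate
9 | [(3R)-7-(benzyloxy)-8-methoxychroman-3-yl](imidazol-1-yl)methanone | O=C(n1ccnc1)[C@H]1COc2c(ccc(OCc3ccccc3)c2OC)C1 | intermediate
10 | (3R)-7-(benzyloxy)-N,8-dimethoxy-N-methylchroman-3-carboxamide | CON(C)C(=O)[C@H]1COc2c(ccc(OCc3ccccc3)c2OC)C1 | intermediate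
11 | 1-[(3R)-7-(benzyloxy)-8-methoxychroman-3-yl]ethan-1-one | CC(=O)[C@H]1COc2c(ccc(OCc3ccccc3)c2OC)C1 | intermediate
12 | N'-{(1E)-1-[(3S)-7-(benzyloxy)-8-methoxychroman-3-yl]ethylidene}-2,4,6-triisopropylbenzenesulfonohydrazide | C/C(=N\NS(=O)(=O)c1c(C(C)C)cc(C(C)C)cc1C(C)C)[C@H]1COc2c(ccc(OCc3ccccc3)c2OC)C1 | intermediate
13 | dimethyl squarate (3,4-dimethoxycyclobut-3-ene-1,2-dione) | COC1=C(OC)C(=O)C1=O | starting material
14 | {1-[(3S)-7-(benzyloxy)-8-methoxychroman-3-yl]ethenyl}lithium | [Li]C(=C)[C@H]1COc2c(ccc(OCc3ccccc3)c2OC)C1 | intermediate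
15 | 4-{1-[(3S)-7-(benzyloxy)-8-methoxychroman-3-yl]ethenyl}-4-hydroxy-2,3-dimethoxycyclobut-2-en-1-one, both C4 epimers | C=C([C@H]1COc2c(ccc(OCc3ccccc3)c2OC)C1)C1(O)C(OC)=C(OC)C1=O | intermediate
16 | 4-{1-[(3S)-7-(benzyloxy)-8-methoxychroman-3-yl]ethenyl}-2,3,4-trimethoxycyclobut-2-en-1-one, both C4 epimers | C=C([C@H]1COc2c(ccc(OCc3ccccc3)c2OC)C1)C1(OC)C(OC)=C(OC)C1=O | intermediate
17 | 3-(benzyloxy)-4-{1-[(3S)-7-(benzyloxy)-8-methoxychroman-3-yl]ethenyl}-2,4-dimethoxycyclobut-2-en-1-one, both C4 epimers | C=C([C@H]1COc2c(ccc(OCc3ccccc3)c2OC)C1)C1(OC)C(OCc2ccccc2)=C(OC)C1=O | intermediate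
18 | (3Z)-3-(benzyloxy)-5-[(3S)-7-(benzyloxy)-8-methoxychroman-3-yl]-2,4-dimethoxyhexa-1,3,5-trien-1-one (dienylketene) | O=C=C(OC)/C(OCc1ccccc1)=C(OC)\C(=C)[C@H]1COc2c(ccc(OCc3ccccc3)c2OC)C1 | intermediate
19 | 3-(benzyloxy)-5-[(3S)-7-(benzyloxy)-8-methoxychroman-3-yl]-2,4-dimethoxycyclohexa-2,4-dien-1-one | O=C1CC([C@H]2COc3c(ccc(OCc4ccccc4)c3OC)C2)=C(OC)C(OCc2ccccc2)=C1OC | intermediate
20 | (3S)-7,3'-bis(benzyloxy)-5'-hydroxy-8,2',4'-trimethoxyisoflavan, i.e. 3-(benzyloxy)-5-[(3S)-7-(benzyloxy)-8-methoxychroman-3-yl]-2,4-dimethoxyphenol | Oc1cc([C@H]2COc3c(ccc(OCc4ccccc4)c3OC)C2)c(OC)c(OCc2ccccc2)c1OC | intermediate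
21 | (3S)-7,3'-bis(benzyloxy)-8,2',4',5'-tetramethoxyisoflavan | COc1cc([C@H]2COc3c(ccc(OCc4ccccc4)c3OC)C2)c(OC)c(OCc2ccccc2)c1OC | intermediate
22 | (3S)-7,3'-dihydroxy-8,2',4',5'-tetramethoxyisoflavan (CNP0201239.1) | COc1cc([C@H]2COc3c(ccc(O)c3OC)C2)c(OC)c(O)c1OC | target

**Count:** 14 steps in total. The longest linear sequence is 14 steps (1 to 22); 5 and 13 enter as bought.

**Steps most likely to fail**

Step 11 (alkoxy exchange). Benzyl oxide may attack the carbonyl carbon C1 and cleave the strained ring, or the exchange may stall at equilibrium.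
- The fallback puts the benzyl group on the squarate before the C–C bond is made. It sets out from 13 and from 14 (generated from 12 as in step 9).
- 13 is treated with one equivalent of BnOH and catalytic Et3N. The mixed diester 3-(benzyloxy)-4-methoxycyclobut-3-ene-1,2-dione F1 is separated from the two symmetrical diesters.
- 14 is added to F1 at −78 °C, and both carbonyl groups are expected to react.
- This gives the wanted carbinol 3-(benzyloxy)-4-alkenyl-4-hydroxy-2-methoxycyclobutenone F2 beside its regioisomer 2-(benzyloxy)-4-alkenyl-4-hydroxy-3-methoxycyclobutenone F3. They are separated by chromatography and assigned by HMBC.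
- F2 is O-methylated with MeI/Ag2O as in step 10 and comes back to the route at 17.
- The price is loss of regiocontrol and of part of 14.

Step 9 (Shapiro reaction and addition). Four processes threaten the step:
- Deprotonation may take C3–H instead of CH3 and then expel the ring C aryloxide.
- The alkenyllithium may be quenched by proton transfer during the warm-up.
- A benzylic OCH2 may be metalated.
- A second addition to the squarate may occur.

The fallback sets out from 11 and replaces the hydrazone chemistry by tin–lithium exchange.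
- 11 is deprotonated at the methyl group with LiN(i-Pr)2 (THF, −78 °C). The kinetic enolate is trapped with N-(5-chloro-2-pyridyl)bis(trifluoromethanesulfonimide) to give the enol triflate F4.
- Pd(PPh3)4, LiCl and Me3SnSnMe3 (THF, 60 °C) convert F4 into the alkenylstannane F5, which can be purified and checked for enantiopurity.
- MeLi (THF, −78 °C) then gives 14 free of sulfinate and without any warm-up. The route is rejoined at 14, with addition to 13 as in step 9.

Step 5 (asymmetric hydrogenation). Facial selectivity may be poor, or turnover slow, on this electron-rich chromene acid. The fallback sets out from 7 and separates diastereomers instead of relying on a chiral catalyst.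
- 7 is hydrogenated with the achiral complex [Ir(cod)(PCy3)(py)]PF6 (H2, CH2Cl2), which spares the benzyl ether, to give the racemic chroman-3-carboxylic acid F6.
- The mixed anhydride (PivCl, Et3N) is treated with lithiated (S)-4-benzyloxazolidin-2-one. This gives the (3R) imide F7 and the (3S) imide F8, which are separated by chromatography or crystallisation and assigned by X-ray analysis.
- F7 with MeNH(OMe)·HCl and AlMe3 (CH2Cl2, 0 °C) gives the Weinreb amide directly, and the route is rejoined at 10.

**Further compounds**
F1 | step 11 | 3-(benzyloxy)-4-methoxycyclobut-3-ene-1,2-dione | COC1=C(OCc2ccccc2)C(=O)C1=O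
F2 | step 11 | 3-(benzyloxy)-4-{1-[(3S)-7-(benzyloxy)-8-methoxychroman-3-yl]ethenyl}-4-hydroxy-2-methoxycyclobut-2-en-1-one, both C4 epimers | C=C([C@H]1COc2c(ccc(OCc3ccccc3)c2OC)C1)C1(O)C(OCc2ccccc2)=C(OC)C1=O
F3 | step 11 | 2-(benzyloxy)-4-{1-[(3S)-7-(benzyloxy)-8-methoxychroman-3-yl]ethenyl}-4-hydroxy-3-methoxycyclobut-2-en-1-one, both C4 epimers | C=C([C@H]1COc2c(ccc(OCc3ccccc3)c2OC)C1)C1(O)C(OC)=C(OCc2ccccc2)C1=O
F4 | step 9 | 1-[(3R)-7-(benzyloxy)-8-methoxychroman-3-yl]ethenyl trifluoromethanesulfonate | C=C(OS(=O)(=O)C(F)(F)F)[C@H]1COc2c(ccc(OCc3ccccc3)c2OC)C1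
F5 | step 9 | {1-[(3R)-7-(benzyloxy)-8-methoxychroman-3-yl]ethenyl}trimethylstannane | C=C([Sn](C)(C)C)[C@H]1COc2c(ccc(OCc3ccccc3)c2OC)C1
F6 | step 5 | rac-7-(benzyloxy)-8-methoxychroman-3-carboxylic acid | OC(=O)C1COc2c(ccc(OCc3ccccc3)c2OC)C1
F7 | step 5 | (4S)-4-benzyl-3-{[(3R)-7-(benzyloxy)-8-methoxychroman-3-yl]carbonyl}oxazolidin-2-one | O=C([C@H]1COc2c(ccc(OCc3ccccc3)c2OC)C1)N1[C@@H](Cc2ccccc2)COC1=O
F8 | step 5 | (4S)-4-benzyl-3-{[(3S)-7-(benzyloxy)-8-methoxychroman-3-yl]carbonyl}oxazolidin-2-one | O=C([C@@H]1COc2c(ccc(OCc3ccccc3)c2OC)C1)N1[C@@H](Cc2ccccc2)COC1=O
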